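**Retrosynthetic overview**
1. The target ⇐ its tri-O-methyl macrocycle, by cleavage of three aryl methyl ethers.
2. The 16-membered ring is the only ring built and is closed in the second-last step. The bond formed is the aryl C–O bond between the ring B phenol oxygen and the fluorine-bearing carbon of ring C, by a catalytic π-arene SNAr ring closure of an open seco-phenol.
3. Seco-phenol ⇐ one hydrogenation (two C=C bonds, one O-benzyl group) of a biaryl bis-stilbene.
4. Biaryl bond between rings A and D ⇐ one-pot borylation/Suzuki coupling of two bromostilbenes.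
5. Each bromostilbene ⇐ Horner–Wadsworth–Emmons olefination of commercial benzyl and benzaldehyde building blocks.

Assumption: the target SMILES has no stereocentre and no defined axis, so "single enantiomer" is read as the constitution drawn and no stereocontrol is needed.

**Route**

Step 1
Reactants: 1 2-bromo-5-methoxybenzyl bromide; 2 triethyl phosphite; 3 3-(benzyloxy)-4-methoxybenzaldehyde (O-benzylisovanillin)
Product: 5 2-(benzyloxy)-4-[(E)-2-(2-bromo-5-methoxyphenyl)ethenyl]-1-methoxybenzene, via benzylphosphonate 4 (not isolated)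
Conditions: 2 (1.2 equiv), neat, 130 °C, 3 h, EtBr distilled off, excess 2 removed in vacuo; then THF, 3 (1.0 equiv), KOtBu (1.3 equiv), 0 °C → rt
Reagents that add atoms: none
Why: Michaelis–Arbuzov reaction of the benzylic bromide (the aryl bromide is inert without a metal catalyst) followed by Horner–Wadsworth–Emmons olefination of the non-enolisable aldehyde, which gives the E-alkene under thermodynamic control of the elimination.

Step 2
Reactants: 6 2-bromo-3-methoxybenzaldehyde; 7 diethyl (4-fluorobenzyl)phosphonate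
Product: 8 2-bromo-1-[(E)-2-(4-fluorophenyl)ethenyl]-3-methoxybenzene
Conditions: KOtBu (1.2 equiv), THF, 0 °C → rt
Reagents that add atoms: none
Why: Horner–Wadsworth–Emmons olefination of a non-enolisable aryl aldehyde with a benzylphosphonate anion gives the E-stilbene, and neither the aryl bromide nor the aryl fluoride reacts with the base at this temperature.

Step 3
Reactants: 5 2-(benzyloxy)-4-[(E)-2-(2-bromo-5-methoxyphenyl)ethenyl]-1-methoxybenzene; 9 bis(pinacolato)diboron; 8 2-bromo-1-[(E)-2-(4-fluorophenyl)ethenyl]-3-methoxybenzene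
Product: 11 2-[(E)-2-(3-(benzyloxy)-4-methoxyphenyl)ethenyl]-2'-[(E)-2-(4-fluorophenyl)ethenyl]-4,6'-dimethoxy-1,1'-biphenyl, via aryl boronate 10 (not isolated)
Conditions: 5, 9 (1.05 equiv), Pd2(dba)3 (2 mol %), XPhos (8 mol %), KOAc (3 equiv), 1,4-dioxane, 100 °C, 3 h; then 8 (0.95 equiv), 3 M aq K3PO4 (3 equiv), 100 °C, 12 h
Reagents that add atoms: none
Why: Miyaura borylation of the less hindered ring A bromide and Suzuki–Miyaura coupling in the same pot, where the bulky biarylphosphine gives a monoligated zerovalent palladium species able to insert into the di-ortho-substituted bromide 8 and to form the tri-ortho-substituted biaryl, while the aryl fluoride, benzyl ether and alkenes are untouched.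

Step 4
Reactants: 11 2-[(E)-2-(3-(benzyloxy)-4-methoxyphenyl)ethenyl]-2'-[(E)-2-(4-fluorophenyl)ethenyl]-4,6'-dimethoxy-1,1'-biphenyl
Product: 12 5-[2-(2'-[2-(4-fluorophenyl)ethyl]-4,6'-dimethoxy-[1,1'-biphenyl]-2-yl)ethyl]-2-methoxyphenol
Conditions: H2 (1 atm), 10 % Pd/C, EtOAc/EtOH 1:1, rt, 16 h
Reagents that add atoms: none
Why: Heterogeneous catalytic hydrogenation saturates both stilbene double bonds and hydrogenolyses the benzyl ether in one operation, while the aryl C–F bond and the aryl methyl ethers are inert under these conditions.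

Step 5
Reactants: 12 5-[2-(2'-[2-(4-fluorophenyl)ethyl]-4,6'-dimethoxy-[1,1'-biphenyl]-2-yl)ethyl]-2-methoxyphenol
Product: 13 tri-O-methyl derivative of the target (the 16-membered macrocycle in which the ring B oxygen meta to its bridge is bonded to C-4 of ring C)
Conditions: [CpRu(MeCN)3]PF6 (20 mol %), Cs2CO3 (2 equiv), degassed THF, 45 °C, pulsed 365 nm LED, 12 added over 10 h to 5 mM
Reagents that add atoms: none
Why: Proposed new method: a light-gated, ruthenium-catalysed π-arene SNAr macro-etherification, in which the CpRu+ fragment binds η6 to the least hindered ring (the para-disubstituted fluoroarene, ring C) and makes its C–F carbon about as electrophilic as that of a nitrofluoroarene, the tethered caesium phenoxide of ring B adds at that carbon and fluoride leaves (addition–elimination), and 365 nm light then detaches the metal from the product and from unproductively bound anisole or phenoxide rings so that the sub-stoichiometric Ru is redistributed until all of 12 has passed through the one complex that reacts irreversibly; the closest known chemistry is the stoichiometric sequence of CpRu+ complexation of a haloarene, room-temperature phenoxide SNAr macrocyclisation and photolytic decomplexation, together with thermal Ru- and Rh-catalysed SNAr of unactivated fluoroarenes by amines and alkoxides, none of which has been run as a catalytic ring closure with a phenoxide.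

Step 6
Reactants: 13 tri-O-methyl derivative of the target
Product: 14 target
Conditions: BBr3 (9 equiv), CH2Cl2, −78 °C → rt; then H2O, 0 °C
Reagents that add atoms: none
Why: Lewis-acid ether cleavage (BBr3 demethylation) removes the three aryl methyl groups by bromide attack on the boron-activated O–CH3 bonds, while the diaryl ether and the bibenzyl bridges have no comparably labile C–O bond.

**Compound list**
1 | 2-bromo-5-methoxybenzyl bromide (1-bromo-2-(bromomethyl)-4-methoxybenzene) | COc1ccc(Br)c(CBr)c1 | starting material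
2 | triethyl phosphite | CCOP(OCC)OCC | starting material
3 | 3-(benzyloxy)-4-methoxybenzaldehyde (O-benzylisovanillin) | COc1ccc(C=O)cc1OCc1ccccc1 | starting material
4 | diethyl (2-bromo-5-methoxybenzyl)phosphonate | CCOP(=O)(Cc1cc(OC)ccc1Br)OCC | intermediate
5 | 2-(benzyloxy)-4-[(E)-2-(2-bromo-5-methoxyphenyl)ethenyl]-1-methoxybenzene | COc1ccc(Br)c(/C=C/c2ccc(OC)c(OCc3ccccc3)c2)c1 | intermediate
6 | 2-bromo-3-methoxybenzaldehyde | COc1cccc(C=O)c1Br | starting material
7 | diethyl (4-fluorobenzyl)phosphonate | CCOP(=O)(Cc1ccc(F)cc1)OCC | starting material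
8 | 2-bromo-1-[(E)-2-(4-fluorophenyl)ethenyl]-3-methoxybenzene | COc1cccc(/C=C/c2ccc(F)cc2)c1Br | intermediate
9 | bis(pinacolato)diboron | CC1(C)OB(OC1(C)C)B1OC(C)(C)C(C)(C)O1 | starting material
10 | 2-{2-[(E)-2-(3-(benzyloxy)-4-methoxyphenyl)ethenyl]-4-methoxyphenyl}-4,4,5,5-tetramethyl-1,3,2-dioxaborolane | COc1ccc(B2OC(C)(C)C(C)(C)O2)c(/C=C/c2ccc(OC)c(OCc3ccccc3)c2)c1 | intermediate
11 | 2-[(E)-2-(3-(benzyloxy)-4-methoxyphenyl)ethenyl]-2'-[(E)-2-(4-fluorophenyl)ethenyl]-4,6'-dimethoxy-1,1'-biphenyl | COc1ccc(-c2c(OC)cccc2/C=C/c2ccc(F)cc2)c(/C=C/c2ccc(OC)c(OCc3ccccc3)c2)c1 | intermediate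
12 | 5-[2-(2'-[2-(4-fluorophenyl)ethyl]-4,6'-dimethoxy-[1,1'-biphenyl]-2-yl)ethyl]-2-methoxyphenol | COc1ccc(-c2c(OC)cccc2CCc2ccc(F)cc2)c(CCc2ccc(OC)c(O)c2)c1 | intermediate
13 | tri-O-methyl derivative of the target (macrocycle of 14 with OMe in place of each OH: ring A para to the biaryl bond, ring B ortho to the diaryl ether oxygen, ring D ortho to the biaryl bond) | COc1ccc2c(c1)CCc1ccc(OC)c(c1)Oc1ccc(cc1)CCc1cccc(OC)c1-2 | intermediate
14 | target (16-membered bis(bibenzyl): rings A and D joined by a biaryl bond ortho to both ethylene bridges; ring B oxygen joined to C-4 of ring C; OH on ring A para to the biaryl bond, on ring B para to its bridge, on ring D ortho to the biaryl bond; no stereocentre) | Oc1ccc2c(c1)CCc1ccc(O)c(c1)Oc1ccc(cc1)CCc1cccc(O)c1-2 | target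

**Step count**
Total: 6 steps (steps 1 and 2 run in parallel). Longest linear sequence: 5 steps (1, 3, 4, 5, 6).

**Three steps most likely to fail, with fallbacks**

Step 5 (the new ring closure). The metal may stay on the electron-rich rings or on the phenoxide, or turnover may be too slow. The fallback closes the same C–O bond by a Chan–Lam coupling of an arylboronate, which is known for macrocyclic diaryl ethers. It sets out from 5 and 6. Compound 5 is borylated in the flask to 10 as in step 3 and coupled with 6 under the same Suzuki conditions to give 2'-[(E)-2-(3-(benzyloxy)-4-methoxyphenyl)ethenyl]-4',6-dimethoxy-[1,1'-biphenyl]-2-carbaldehyde F1. Horner–Wadsworth–Emmons olefination with commercial diethyl [4-(4,4,5,5-tetramethyl-1,3,2-dioxaborolan-2-yl)benzyl]phosphonate (KOtBu, THF, 0 °C) gives 2-{4-[(E)-2-(2'-[(E)-2-(3-(benzyloxy)-4-methoxyphenyl)ethenyl]-4',6-dimethoxy-[1,1'-biphenyl]-2-yl)ethenyl]phenyl}-4,4,5,5-tetramethyl-1,3,2-dioxaborolane F2. Hydrogenation (H2, Pd/C, EtOAc/EtOH), which leaves the aryl boronate intact, gives 2-methoxy-5-[2-(4,6'-dimethoxy-2'-{2-[4-(4,4,5,5-tetramethyl-1,3,2-dioxaborolan-2-yl)phenyl]ethyl}-[1,1'-biphenyl]-2-yl)ethyl]phenol F3. Ring closure with Cu(OAc)2 (2 equiv), B(OH)3, Et3N, 4 Å molecular sieves, MeCN, air, 60 °C at 3 mM comes back to the route at 13.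

Step 3 (one-pot borylation and coupling to a tri-ortho-substituted biaryl). Protodeboronation of 10 or slow insertion into hindered 8 may lower the yield. The fallback forms the biaryl bond earlier, with a small pre-formed boronic acid, and builds the A–B bridge afterwards. It sets out from 8. Suzuki coupling of 8 with commercial (2-formyl-4-methoxyphenyl)boronic acid (Pd(OAc)2, SPhos, K3PO4, toluene/H2O, 90 °C) gives 2'-[(E)-2-(4-fluorophenyl)ethenyl]-4,6'-dimethoxy-[1,1'-biphenyl]-2-carbaldehyde F4. Commercial 3-(benzyloxy)-4-methoxybenzyl alcohol and PPh3·HBr (MeCN, reflux) give [3-(benzyloxy)-4-methoxybenzyl]triphenylphosphonium bromide F5. Wittig olefination of F4 with the ylide from F5 (KOtBu, THF, 0 °C) gives 11 mixed with its isomer 2-[(Z)-2-(3-(benzyloxy)-4-methoxyphenyl)ethenyl]-2'-[(E)-2-(4-fluorophenyl)ethenyl]-4,6'-dimethoxy-1,1'-biphenyl F6. The mixture is hydrogenated as in step 4 and comes back to the route at 12.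

Step 4 (three reductions in one operation). Catalyst poisoning by residues from step 3, or slow O-debenzylation, may leave the reaction incomplete. The fallback separates the two tasks and uses no heterogeneous catalyst. It sets out from 11. Diimide reduction (TsNHNH2, NaOAc, THF/H2O, reflux) saturates both alkenes and gives 2-(benzyloxy)-4-[2-(2'-[2-(4-fluorophenyl)ethyl]-4,6'-dimethoxy-[1,1'-biphenyl]-2-yl)ethyl]-1-methoxybenzene F7. Selective Lewis-acid debenzylation (BCl3, pentamethylbenzene, CH2Cl2, −78 °C), which spares the methyl ethers, comes back to the route at 12.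

**Further compounds**
F1 | step 5 | 2'-[(E)-2-(3-(benzyloxy)-4-methoxyphenyl)ethenyl]-4',6-dimethoxy-[1,1'-biphenyl]-2-carbaldehyde | COc1ccc(-c2c(OC)cccc2C=O)c(/C=C/c2ccc(OC)c(OCc3ccccc3)c2)c1
F2 | step 5 | 2-{4-[(E)-2-(2'-[(E)-2-(3-(benzyloxy)-4-methoxyphenyl)ethenyl]-4',6-dimethoxy-[1,1'-biphenyl]-2-yl)ethenyl]phenyl}-4,4,5,5-tetramethyl-1,3,2-dioxaborolane | COc1ccc(-c2c(OC)cccc2/C=C/c2ccc(B3OC(C)(C)C(C)(C)O3)cc2)c(/C=C/c2ccc(OC)c(OCc3ccccc3)c2)c1
F3 | step 5 | 2-methoxy-5-[2-(4,6'-dimethoxy-2'-{2-[4-(4,4,5,5-tetramethyl-1,3,2-dioxaborolan-2-yl)phenyl]ethyl}-[1,1'-biphenyl]-2-yl)ethyl]phenol | COc1ccc(-c2c(OC)cccc2CCc2ccc(B3OC(C)(C)C(C)(C)O3)cc2)c(CCc2ccc(OC)c(O)c2)c1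
F4 | step 3 | 2'-[(E)-2-(4-fluorophenyl)ethenyl]-4,6'-dimethoxy-[1,1'-biphenyl]-2-carbaldehyde | COc1ccc(-c2c(OC)cccc2/C=C/c2ccc(F)cc2)c(C=O)c1
F5 | step 3 | [3-(benzyloxy)-4-methoxybenzyl]triphenylphosphonium bromide | COc1ccc(C[P+](c2ccccc2)(c2ccccc2)c2ccccc2)cc1OCc1ccccc1.[Br-]
F6 | step 3 | 2-[(Z)-2-(3-(benzyloxy)-4-methoxyphenyl)ethenyl]-2'-[(E)-2-(4-fluorophenyl)ethenyl]-4,6'-dimethoxy-1,1'-biphenyl | COc1ccc(-c2c(OC)cccc2/C=C/c2ccc(F)cc2)c(/C=C\c2ccc(OC)c(OCc3ccccc3)c2)c1
F7 | step 4 | 2-(benzyloxy)-4-[2-(2'-[2-(4-fluorophenyl)ethyl]-4,6'-dimethoxy-[1,1'-biphenyl]-2-yl)ethyl]-1-methoxybenzene | COc1ccc(-c2c(OC)cccc2CCc2ccc(F)cc2)c(CCc2ccc(OC)c(OCc3ccccc3)c2)c1
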